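Assumption: the diterpene chain is numbered C1 (benzylic CH2) to C15 (the carbon that carries the two terminal methyls and the lactone oxygen), with methyls on C3, C7 and C11; allyl 4-hydroxybenzoate, (2E,6E)-farnesyl bromide and methyl (S)-glycidate are taken as commercial.

**Retrosynthetic overview**
1. Target ⇐ its O-pivaloyl (10R,11R)-epoxide isomer, by stereospecific epoxide inversion (hydrolysis, then re-closure) and ester cleavage.
2. Cyclohexene ring (C2–C7 bond, C6–Br) ⇐ transannular bromocyclisation, triggered at an anode, of a 20-membered macrolactone; this ring is formed last.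
3. 20-membered bromolactone (C14–Br, ester on O15) ⇐ 19-membered C14 lactone by 1,2-acyl shift with bromide inversion ⇐ Shiina lactonisation of the seco acid.
4. C10/C11 epoxide ⇐ epoxidation directed by the C14 hydroxyl, the only stereocentre that is bought (methyl (S)-glycidate).
5. Chain ⇐ C12–C13 alkylation of a glycidate-derived hydroxy sulfone with a 12-bromofarnesyl benzoate; ring order: arene (bought), 19-membered lactone, 20-membered lactone, cyclohexene, epoxide re-closed.

**Route**

Step 1
Reactants: 1 allyl 4-hydroxybenzoate; 2 (2E,6E)-farnesyl bromide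
Product: 4 allyl 3-[(2E,6E)-farnesyl]-4-(pivaloyloxy)benzoate, via phenol 3 (not isolated)
Conditions: NaH, toluene, 0 °C → rt; then t-BuCOCl, Et3N, DMAP (cat.), rt
Reagents that add atoms: pivaloyl chloride, CC(C)(C)C(Cl)=O
Why: The sodium phenoxide, a tight ion pair in toluene with its para position blocked, is C-alkylated at the ortho carbon by the primary end of the allylic bromide (phenoxide ortho-C-allylation, E geometry kept), and the phenol is then capped in the same flask as a base-stable, ring-deactivating pivalate.

Step 2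
Reactants: 4 allyl 3-[(2E,6E)-farnesyl]-4-(pivaloyloxy)benzoate
Product: 5 allyl 3-[(2E,6E,10E)-12-hydroxyfarnesyl]-4-(pivaloyloxy)benzoate
Conditions: SeO2 (0.2 equiv), t-BuOOH, salicylic acid (cat.), CH2Cl2, 0 °C → rt
Reagents that add atoms: tert-butyl hydroperoxide, CC(C)(C)OO (oxygen atom, passed on by catalytic SeO2)
Why: Sharpless SeO2/t-BuOOH allylic oxidation (ene reaction then [2,3]-shift) goes to the (E)-methyl of the most exposed, terminal trisubstituted alkene and gives the (E)-allylic alcohol.

Step 3
Reactants: 5 allyl 3-[(2E,6E,10E)-12-hydroxyfarnesyl]-4-(pivaloyloxy)benzoate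
Product: 6 allyl 3-[(2E,6E,10E)-12-bromofarnesyl]-4-(pivaloyloxy)benzoate
Conditions: CBr4, PPh3, CH2Cl2, −30 °C
Reagents that add atoms: carbon tetrabromide, BrC(Br)(Br)Br
Why: Appel bromination of a primary allylic alcohol is fast at low temperature and proceeds without allylic transposition or loss of alkene geometry.

Step 4
Reactants: 7 methyl (S)-glycidate
Product: 9 (R)-3-methyl-1-(phenylsulfonyl)butane-2,3-diol, via epoxy alcohol 8 (not isolated)
Conditions: MeMgCl (2.1 equiv), THF, −78 → −40 °C; pH 7 phosphate buffer; then PhSO2Na, H2O/THF, 60 °C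
Reagents that add atoms: methylmagnesium chloride, C[Mg]Cl; sodium benzenesulfinate, [Na+].[O-]S(=O)c1ccccc1
Why: Double Grignard addition to the ester leaves the epoxide and the bought stereocentre untouched, and the sulfinate then opens the epoxide by SN2 at its CH2 end (the buffer suppresses Payne rearrangement), so the future C14 keeps the bought arrangement (it reads R in 9 only because the sulfonyl group changes the CIP priorities).

Step 5
Reactants: 6 allyl 3-[(2E,6E,10E)-12-bromofarnesyl]-4-(pivaloyloxy)benzoate; 9 (R)-3-methyl-1-(phenylsulfonyl)butane-2,3-diol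
Product: 10 allyl 3-[(2E,6E,10E)-14,15-dihydroxy-3,7,11,15-tetramethyl-13-(phenylsulfonyl)hexadeca-2,6,10-trienyl]-4-(pivaloyloxy)benzoate
Conditions: 9, n-BuLi (3 equiv), THF/DMPU, −78 → −20 °C; then 6, −78 → −40 °C
Reagents that add atoms: none
Why: Alkylation of the β-oxido α-sulfonyl carbanion (sulfone alkylation, SN2 at the primary allylic bromide) forms C12–C13 without touching the alkene geometries or C14; the new C13 centre is a mixture that step 6 erases.

Step 6
Reactants: 10 the C13 sulfone from step 5
Product: 11 allyl 3-[(2E,6E,10E,14S)-14,15-dihydroxy-3,7,11,15-tetramethylhexadeca-2,6,10-trienyl]-4-(pivaloyloxy)benzoate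
Conditions: Na(Hg) (6 %), Na2HPO4, MeOH/THF, −20 °C
Reagents that add atoms: none
Why: Buffered reductive desulfonylation (Julia-type Na(Hg) cleavage) replaces the sulfonyl group by hydrogen, and the free β-hydroxyl does not eliminate, so C13 becomes CH2 and C14 is (S).

Step 7
Reactants: 11 the (14S)-14,15-diol triene
Product: 12 its (10R,11R)-10,11-epoxide (14S)
Conditions: VO(acac)2 (5 mol %), t-BuOOH (decane), NaOAc, toluene, 0 °C → rt
Reagents that add atoms: tert-butyl hydroperoxide, CC(C)(C)OO
Why: Kishi-type hydroxyl-directed vanadium epoxidation reaches only the bishomoallylic C10=C11, through a chair-like vanadate transition state with the C15 group and the C11 methyl pseudo-equatorial (the sense that leads to 2,5-trans tetrahydrofurans); from the (14S) carbinol this sets (10R,11R), the mirror image of the epoxide needed, which steps 12 and 13 invert stereospecifically.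

Step 8
Reactants: 12 the (10R,11R,14S)-epoxy diol allyl ester
Product: 13 the corresponding free benzoic acid (seco acid)
Conditions: Pd(PPh3)4 (5 mol %), pyrrolidine, THF, 0 °C; pH 5 work-up, used at once
Reagents that add atoms: none
Why: Zerovalent palladium ionises the allyl ester to a π-allyl complex that pyrrolidine captures (Tsuji–Trost deallylation), which frees the acid under neutral conditions that spare the epoxy alcohol and the aryl pivalate.

Step 9
Reactants: 13 the seco acid
Product: 14 19-membered macrolactone closed through O14, with the C15 carbinol free (10R,11R,14S)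
Conditions: 2-methyl-6-nitrobenzoic anhydride, DMAP, CH2Cl2 (1 mM, slow addition), rt
Reagents that add atoms: none
Why: Shiina macrolactonisation acylates only the secondary C14 hydroxyl (the tertiary C15 hydroxyl is inert) with retention at C14, under basic conditions that keep the epoxide intact.

Step 10
Reactants: 14 the 19-membered C14 lactone
Product: 15 20-membered macrolactone closed through O15 with (14R)-bromide (10R,11R,14R)
Conditions: Me2C=C(Br)NMe2, 2,6-di-tert-butylpyridine (0.2 equiv), CH2Cl2, −20 °C → rt
Reagents that add atoms: 1-bromo-N,N,2-trimethylprop-1-en-1-amine, CC(C)=C(Br)N(C)C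
Why: The Ghosez-type bromoenamine turns the tertiary alcohol into a leaving group whose departure is assisted by the neighbouring C14 ester carbonyl (Winstein neighbouring-group participation, bridged acyloxonium ion, as in diol-to-bromoester conversions), and bromide opens the bridged ion by SN2 at the secondary C14 with inversion, which gives (14R)-Br, moves the ester to O15 and enlarges the ring by one atom.

Step 11
Reactants: 15 the 20-membered bromolactone
Product: 16 O-pivaloyl (6S,7S,10R,11R,14R)-bromocyclised macrolide with the 16-membered lactone and the tetrasubstituted C2=C3 cyclohexene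
Conditions: undivided cell, graphite anode, Pt cathode, constant current, 2.2 F/mol; Et4NBr (1.05 equiv, added slowly), Bu4NPF6, (CF3)2CHOH/CH2Cl2 1:4, −20 °C
Reagents that add atoms: tetraethylammonium bromide, CC[N+](CC)(CC)CC.[Br-]
Why: Proposed new method: bromide is oxidised at the anode (about +0.9 V, far below the acylated arene, the alkenes and the epoxide) to Br2, which the alkoxide formed at the cathode from (CF3)2CHOH converts into the hypobromite (CF3)2CHOBr, an electrophilic-bromine carrier with no nucleophilic counter-ion while free bromide stays low; Br+ is passed reversibly to the trisubstituted alkenes, but only the C6=C7 bromiranium ion has a productive outlet, a chair-like transannular attack of C2=C3 on C7 (anti addition across the E-alkene fixes C6 relative to C7, and the face is set by the ring conformation imposed by C10, C11 and C14, expected 6S,7S), after which the tertiary C3 cation loses the C2 proton to the alkoxide to give the tetrasubstituted alkene; the closest known chemistry is anodic bromide-mediated bromolactonisation and bromoetherification of alkenes and chemical bromonium polyene cyclisation with bromosulfonium reagents, neither shown for a transannular carbocyclisation.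

Step 12
Reactants: 16 the bromocyclised (10R,11R)-epoxide
Product: 17 the (10R,11S)-10,11-diol (6S,7S,14R unchanged)
Conditions: HClO4 (0.3 M aq.), THF, 0 °C
Reagents that add atoms: water, O
Why: Acid-catalysed epoxide hydrolysis, in which water attacks the protonated epoxide at the tertiary C11 from the rear (SN1-like, inversion at C11, C10 untouched).

Step 13
Reactants: 17 the (10R,11S)-diol
Product: 20 target (6S,7S,10S,11S,14R)-macrolide CNP0420597.1, via mesylate 18 (not isolated), via pivalate epoxide 19 (not isolated)
Conditions: MsCl, Et3N, CH2Cl2, −20 °C; then K2CO3, MeOH, 0 °C → rt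
Reagents that add atoms: none
Why: Selective mesylation of the secondary C10 hydroxyl and intramolecular Williamson displacement by the C11 alkoxide invert C10, so the epoxide re-forms as (10S,11S) (net double inversion of the step 7 epoxide), and methanolysis of the aryl pivalate then frees the phenol.

**Compound list**

1 | allyl 4-hydroxybenzoate | C=CCOC(=O)c1ccc(O)cc1 | starting material
2 | (2E,6E)-farnesyl bromide | BrC/C=C(\C)CC/C=C(\C)CCC=C(C)C | starting material
3 | allyl 4-hydroxy-3-[(2E,6E)-farnesyl]benzoate (sodium phenoxide in the flask) | C=CCOC(=O)c1ccc(O)c(C/C=C(\C)CC/C=C(\C)CCC=C(C)C)c1 | intermediate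
4 | allyl 3-[(2E,6E)-farnesyl]-4-(pivaloyloxy)benzoate | C=CCOC(=O)c1ccc(OC(=O)C(C)(C)C)c(C/C=C(\C)CC/C=C(\C)CCC=C(C)C)c1 | intermediate
5 | allyl 3-[(2E,6E,10E)-12-hydroxy-3,7,11-trimethyldodeca-2,6,10-trienyl]-4-(pivaloyloxy)benzoate | C=CCOC(=O)c1ccc(OC(=O)C(C)(C)C)c(C/C=C(\C)CC/C=C(\C)CC/C=C(\C)CO)c1 | intermediate
6 | allyl 3-[(2E,6E,10E)-12-bromo-3,7,11-trimethyldodeca-2,6,10-trienyl]-4-(pivaloyloxy)benzoate | C=CCOC(=O)c1ccc(OC(=O)C(C)(C)C)c(C/C=C(\C)CC/C=C(\C)CC/C=C(\C)CBr)c1 | intermediate
7 | methyl (S)-oxirane-2-carboxylate (methyl (S)-glycidate) | COC(=O)[C@@H]1CO1 | starting material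
8 | (S)-2-(oxiran-2-yl)propan-2-ol | CC(C)(O)[C@@H]1CO1 | intermediate
9 | (R)-3-methyl-1-(phenylsulfonyl)butane-2,3-diol (same spatial arrangement as in 7) | CC(C)(O)[C@@H](O)CS(=O)(=O)c1ccccc1 | intermediate
10 | allyl 3-[(2E,6E,10E)-14,15-dihydroxy-3,7,11,15-tetramethyl-13-(phenylsulfonyl)hexadeca-2,6,10-trienyl]-4-(pivaloyloxy)benzoate; C14 as bought (R by CIP here), both C13 epimers | C=CCOC(=O)c1ccc(OC(=O)C(C)(C)C)c(C/C=C(\C)CC/C=C(\C)CC/C=C(\C)CC([C@H](O)C(C)(C)O)S(=O)(=O)c2ccccc2)c1 | intermediate
11 | allyl 3-[(2E,6E,10E,14S)-14,15-dihydroxy-3,7,11,15-tetramethylhexadeca-2,6,10-trienyl]-4-(pivaloyloxy)benzoate | C=CCOC(=O)c1ccc(OC(=O)C(C)(C)C)c(C/C=C(\C)CC/C=C(\C)CC/C=C(\C)CC[C@H](O)C(C)(C)O)c1 | intermediate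
12 | (10R,11R)-10,11-epoxide of 11 (2E,6E,14S) | C=CCOC(=O)c1ccc(OC(=O)C(C)(C)C)c(C/C=C(\C)CC/C=C(\C)CC[C@H]2O[C@]2(C)CC[C@H](O)C(C)(C)O)c1 | intermediate
13 | free benzoic acid of 12 (seco acid) | OC(=O)c1ccc(OC(=O)C(C)(C)C)c(C/C=C(\C)CC/C=C(\C)CC[C@H]2O[C@]2(C)CC[C@H](O)C(C)(C)O)c1 | intermediate
14 | 19-membered macrolactone of 13 through O14, C15 carbinol free, (2E,6E,10R,11R,14S) | O=C1O[C@H](C(C)(C)O)CC[C@@]2(C)O[C@@H]2CC/C(C)=C/CC/C(C)=C/Cc2cc1ccc2OC(=O)C(C)(C)C | intermediate
15 | 20-membered macrolactone through O15 with bromide on C14, (2E,6E,10R,11R,14R) | O=C1OC(C)(C)[C@H](Br)CC[C@@]2(C)O[C@@H]2CC/C(C)=C/CC/C(C)=C/Cc2cc1ccc2OC(=O)C(C)(C)C | intermediate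
16 | O-pivaloyl bromocyclised macrolide, (6S,7S,10R,11R,14R), tetrasubstituted C2=C3 | CC1=C2Cc3cc(ccc3OC(=O)C(C)(C)C)C(=O)OC(C)(C)[C@H](Br)CC[C@@]3(C)O[C@@H]3CC[C@]2(C)[C@@H](Br)CC1 | intermediate
17 | (10R,11S)-10,11-diol from 16, (6S,7S,14R) | CC1=C2Cc3cc(ccc3OC(=O)C(C)(C)C)C(=O)OC(C)(C)[C@H](Br)CC[C@](C)(O)[C@H](O)CC[C@]2(C)[C@@H](Br)CC1 | intermediate
18 | C10 methanesulfonate of 17 | CC1=C2Cc3cc(ccc3OC(=O)C(C)(C)C)C(=O)OC(C)(C)[C@H](Br)CC[C@](C)(O)[C@H](OS(C)(=O)=O)CC[C@]2(C)[C@@H](Br)CC1 | intermediate
19 | O-pivaloyl derivative of the target, (6S,7S,10S,11S,14R) | CC1=C2Cc3cc(ccc3OC(=O)C(C)(C)C)C(=O)OC(C)(C)[C@H](Br)CC[C@]3(C)O[C@H]3CC[C@]2(C)[C@@H](Br)CC1 | intermediate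
20 | CNP0420597.1, (6S,7S,10S,11S,14R) | CC1=C2Cc3cc(ccc3O)C(=O)OC(C)(C)[C@H](Br)CC[C@]3(C)O[C@H]3CC[C@]2(C)[C@@H](Br)CC1 | target

**Step count and risks**

Total step count: 13. Longest linear sequence: 12 (steps 1–3 and 5–13; step 4 is a one-step side branch). The count is set by three needs: the chain must be assembled around one bought stereocentre, C10=C11 must be singled out among three like alkenes, and the tertiary ester must be made without acylating a tertiary alcohol.

The three steps most likely to fail:

Step 11 (the proposed new step). It can fail by vicinal dibromide formation, by attack of the epoxide oxygen on the bromiranium ion, by bromination of the product alkene, by the wrong alkene isomer on proton loss, or by the wrong face at C6=C7. The fallback is the known stoichiometric bromonium polyene cyclisation: 15 is treated with Et2SBr·SbBrCl5 in MeNO2 at −25 °C and comes back to the route at 16. This fallback makes no new compound (F0).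

Step 10. Bromide may open the bridged ion at the tertiary C15, or the tertiary cation may eliminate. The fallback installs the bromide before lactonisation and sets out from 12. 1,1'-Sulfonyldiimidazole and NaH give the 14,15-cyclic sulfate F3. LiBr opens it by SN2 at the secondary C14 with inversion, and the labile tertiary sulfate half-ester hydrolyses on buffered aqueous work-up to the (14R)-bromohydrin allyl ester F4. Pd(PPh3)4 and pyrrolidine free the bromohydrin acid F5, which is lactonised at the tertiary hydroxyl under forcing Yamaguchi conditions (2,4,6-trichlorobenzoyl chloride, Et3N, DMAP, toluene, 80 °C). The fallback comes back to the route at 15.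

Step 7. The facial preference may be weak, or the epoxy alcohol may close to a tetrahydrofuran in the flask; the absolute sense assumed (2,5-trans type) also decides which glycidate enantiomer is bought. The fallback lets the macrocycle, not the open chain, present the alkene and sets out from 11. Deallylation (Pd(PPh3)4, pyrrolidine) gives the triene seco acid F1, and Shiina lactonisation gives the 19-membered triene lactone F2, in which the C14 oxygen is acylated and can no longer cyclise. VO(acac)2/t-BuOOH, now directed by the free tertiary C15 hydroxyl that the ring holds next to C10=C11 only, then gives the epoxide. The fallback comes back to the route at 14.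

Further compounds
F1 | step 7 | triene seco acid, free acid of 11 (2E,6E,10E,14S) | OC(=O)c1ccc(OC(=O)C(C)(C)C)c(C/C=C(\C)CC/C=C(\C)CC/C=C(\C)CC[C@H](O)C(C)(C)O)c1
F2 | step 7 | 19-membered triene lactone of F1 through O14, C15 carbinol free (2E,6E,10E,14S) | O=C1O[C@H](C(C)(C)O)CC/C(C)=C/CC/C(C)=C/CC/C(C)=C/Cc2cc1ccc2OC(=O)C(C)(C)C
F3 | step 10 | 14,15-cyclic sulfate of 12 | C=CCOC(=O)c1ccc(OC(=O)C(C)(C)C)c(C/C=C(\C)CC/C=C(\C)CC[C@H]2O[C@]2(C)CC[C@@H]3OS(=O)(=O)OC3(C)C)c1
F4 | step 10 | (14R)-14-bromo-15-hydroxy allyl ester, (10R,11R)-epoxide | C=CCOC(=O)c1ccc(OC(=O)C(C)(C)C)c(C/C=C(\C)CC/C=C(\C)CC[C@H]2O[C@]2(C)CC[C@@H](Br)C(C)(C)O)c1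
F5 | step 10 | free benzoic acid of F4 | OC(=O)c1ccc(OC(=O)C(C)(C)C)c(C/C=C(\C)CC/C=C(\C)CC[C@H]2O[C@]2(C)CC[C@@H](Br)C(C)(C)O)c1
F0 | step 11 | none | none
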